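The pyran ring of the top epicatechin unit is closed at C3–C4. A benzylic sulfonium ylide (future C4), generated under near-neutral conditions from a tosylhydrazone by Rh carbenoid transfer to a sulfide, adds to a tethered (R)-2-aryl-2-aryloxyacetaldehyde (C3) and collapses to a 3,4-oxirane. The step exploits the vicinal C3–O/C4 pattern of this ring next to the electron-rich A ring: oxirane closure needs trans-diaxial alkoxide and sulfonium with the C2 aryl equatorial, so a temporary epoxide cis to the aryl results, which flavene epoxidation cannot give. Its C4–O bond is then cleaved by C6 of a bromine-capped unit (4β→6); two orthogonal interflavan couplings and hydrogenolysis complete the tetramer.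

Key step: step 14

Remark: α/β follow flavan usage for 2R units: the C2 aryl is α, and a 4β substituent lies on the opposite ring face (trans to the 3-OH of an epicatechin unit). Atom numbers used for open-chain precursors are those of the future flavan ring.

Step 1
Reactants: 1 (−)-epicatechin
Product: 2 5,7,3',4'-tetra-O-benzyl-(−)-epicatechin
Conditions: BnBr (4.4 equiv), K2CO3, DMF, 0 °C to rt
Reagents that add atoms: benzyl bromide, BrCc1ccccc1
Why: Williamson etherification; the four phenols are far more acidic than the secondary 3-OH, so carbonate should benzylate only them and no stereocentre is touched.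

Step 2
Reactants: 2 5,7,3',4'-tetra-O-benzyl-(−)-epicatechin
Product: 3 8-bromo-5,7,3',4'-tetra-O-benzyl-(−)-epicatechin
Conditions: NBS (1.0 equiv), CH2Cl2, −78 °C to rt
Reagents that add atoms: N-bromosuccinimide, O=C1CCC(=O)N1Br
Why: Electrophilic aromatic bromination should go to C8, the most nucleophilic A-ring position, which caps it so that later Friedel–Crafts couplings of this unit occur at C6.

Step 3
Reactants: 3 8-bromo-5,7,3',4'-tetra-O-benzyl-(−)-epicatechin
Product: 4 8-bromo-4β-(2-ethoxyethoxy)-5,7,3',4'-tetra-O-benzylepicatechin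
Conditions: DDQ (2 equiv), 2-ethoxyethanol (5 equiv), CH2Cl2, rt
Reagents that add atoms: 2-ethoxyethanol, CCOCCO
Why: DDQ benzylic oxidation (hydride abstraction at C4) gives a quinone-methide-type cation that the alcohol should trap on the face trans to the 3-OH, setting the 4β ether.

Step 4
Reactants: 4 8-bromo-4β-(2-ethoxyethoxy)-5,7,3',4'-tetra-O-benzylepicatechin
Product: 5 8-bromo-4β-(2,6-dimethylphenylthio)-5,7,3',4'-tetra-O-benzylepicatechin
Conditions: 2,6-dimethylbenzenethiol (3 equiv), BF3·OEt2 (cat.), CH2Cl2, −78 to −40 °C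
Reagents that add atoms: 2,6-dimethylbenzenethiol, Cc1cccc(C)c1S
Why: Lewis-acid ionisation of the C4 ether and capture of the cation by the soft thiol trans to the 3-OH (SN1 thioetherification) should give a 4β thioether that is inert to hard Lewis acids and serves as a latent leaving group.

Step 5
Reactants: 2 5,7,3',4'-tetra-O-benzyl-(−)-epicatechin
Product: 6 4β-(2-ethoxyethoxy)-5,7,3',4'-tetra-O-benzylepicatechin
Conditions: DDQ (2 equiv), 2-ethoxyethanol (5 equiv), CH2Cl2, rt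
Reagents that add atoms: 2-ethoxyethanol, CCOCCO
Why: The same DDQ benzylic oxidation at C4 with alcohol capture trans to the 3-OH should give the 4β ether while C8 stays free as the nucleophilic site of this unit.

Step 6
Reactants: 7 2,4,6-trihydroxybenzaldehyde
Product: 8 2,4-bis(benzyloxy)-6-hydroxybenzaldehyde
Conditions: BnBr (2.05 equiv), K2CO3 (2.2 equiv), DMF, rt
Reagents that add atoms: benzyl bromide, BrCc1ccccc1
Why: Williamson etherification should stop after the 4-OH and one ortho-OH because the remaining ortho-OH is deactivated by its hydrogen bond to the formyl group.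

Step 7
Reactants: 8 2,4-bis(benzyloxy)-6-hydroxybenzaldehyde
Product: 9 2,4-bis(benzyloxy)-3,5-dibromo-6-hydroxybenzaldehyde
Conditions: NBS (2.1 equiv), CH2Cl2, 0 °C
Reagents that add atoms: N-bromosuccinimide, O=C1CCC(=O)N1Br
Why: Electrophilic aromatic bromination should fill both remaining ring positions (each ortho/para to three oxygens), capping the future C6 and C8 of the top unit against self-condensation.

Step 8
Reactants: 10 3,4-bis(benzyloxy)benzaldehyde
Product: 11 ethyl (E)-3-[3,4-bis(benzyloxy)phenyl]prop-2-enoate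
Conditions: triethyl phosphonoacetate, NaH, THF, 0 °C to rt
Reagents that add atoms: triethyl phosphonoacetate, CCOC(=O)CP(=O)(OCC)OCC
Why: Horner–Wadsworth–Emmons olefination with a stabilised phosphonate should give the E enoate.

Step 9
Reactants: 11 ethyl (E)-3-[3,4-bis(benzyloxy)phenyl]prop-2-enoate
Product: 12 (E)-3-[3,4-bis(benzyloxy)phenyl]prop-2-en-1-ol
Conditions: DIBAL-H (2.2 equiv), CH2Cl2, −78 °C; Rochelle salt
Reagents that add atoms: none
Why: DIBAL-H 1,2-reduction of the enoate should give the allylic alcohol with the E alkene intact.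

Step 10
Reactants: 12 (E)-3-[3,4-bis(benzyloxy)phenyl]prop-2-en-1-ol
Product: 13 (E)-3-[3,4-bis(benzyloxy)phenyl]prop-2-en-1-yl methyl carbonate
Conditions: ClCO2Me, pyridine, CH2Cl2, 0 °C
Reagents that add atoms: methyl chloroformate, COC(=O)Cl
Why: O-acylation of the primary alcohol should give the linear allylic carbonate needed for iridium allyl chemistry.

Step 11
Reactants: 9 2,4-bis(benzyloxy)-3,5-dibromo-6-hydroxybenzaldehyde; 13 (E)-3-[3,4-bis(benzyloxy)phenyl]prop-2-en-1-yl methyl carbonate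
Product: 14 2,4-bis(benzyloxy)-3,5-dibromo-6-{[(1S)-1-[3,4-bis(benzyloxy)phenyl]prop-2-en-1-yl]oxy}benzaldehyde
Conditions: LiOtBu (1.0 equiv), [Ir(cod)Cl]2 (2 mol%), chiral phosphoramidite (4 mol%, enantiomer chosen for the S ether), THF, rt to 50 °C
Reagents that add atoms: none
Why: Iridium-catalysed asymmetric allylic etherification; the aryloxide should attack the aryl-substituted terminus of the allyl-iridium complex (branched selectivity) and the ligand sets the S benzylic centre that becomes C2.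

Step 12
Reactants: 14 2,4-bis(benzyloxy)-3,5-dibromo-6-{[(1S)-1-[3,4-bis(benzyloxy)phenyl]prop-2-en-1-yl]oxy}benzaldehyde
Product: 15 N'-[(E)-(2,4-bis(benzyloxy)-3,5-dibromo-6-{[(1S)-1-[3,4-bis(benzyloxy)phenyl]prop-2-en-1-yl]oxy}phenyl)methylidene]-4-methylbenzenesulfonohydrazide
Conditions: TsNHNH2 (1.1 equiv), MeOH/THF, 50 °C
Reagents that add atoms: 4-methylbenzenesulfonohydrazide, Cc1ccc(cc1)S(=O)(=O)NN
Why: Condensation of the aryl aldehyde with tosylhydrazide should give the E tosylhydrazone, the latent diazo precursor at the future C4, while alkene and ether stereocentre are inert.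

Step 13
Reactants: 15 N'-[(E)-(2,4-bis(benzyloxy)-3,5-dibromo-6-{[(1S)-1-[3,4-bis(benzyloxy)phenyl]prop-2-en-1-yl]oxy}phenyl)methylidene]-4-methylbenzenesulfonohydrazide
Product: 16 N'-[(E)-(2,4-bis(benzyloxy)-3,5-dibromo-6-{[(1R)-1-[3,4-bis(benzyloxy)phenyl]-2-oxoethyl]oxy}phenyl)methylidene]-4-methylbenzenesulfonohydrazide
Conditions: OsO4 (2 mol%), NaIO4 (4 equiv), 2,6-lutidine (2 equiv), dioxane/H2O 3:1, rt; used crude at once
Reagents that add atoms: osmium tetroxide, O=[Os](=O)(=O)=O (catalytic oxygen carrier); sodium periodate, [Na+].[O-]I(=O)(=O)=O (terminal oxygen source)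
Why: Lemieux–Johnson oxidation; the only alkene is dihydroxylated and cleaved to the C3 aldehyde under lutidine-buffered conditions that should neither enolise the new aldehyde nor harm the hydrazone, the stereocentre being unchanged in space (renamed R by priority).

Step 14
Reactants: 16 N'-[(E)-(2,4-bis(benzyloxy)-3,5-dibromo-6-{[(1R)-1-[3,4-bis(benzyloxy)phenyl]-2-oxoethyl]oxy}phenyl)methylidene]-4-methylbenzenesulfonohydrazide
Product: 19 (2R,3R,4R)-6,8-dibromo-5,7,3',4'-tetrakis(benzyloxy)-3,4-epoxyflavan (oxirane oxygen cis to the C2 aryl), via aryldiazomethane 17 (not isolated), via sulfonium ylide 18 (not isolated)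
Conditions: NaHMDS (1.0 equiv), THF, −78 °C; then Rh2(OAc)4 (2 mol%), tetrahydrothiophene (5 equiv), BnEt3NCl (10 mol%), MeCN, 40 °C, 0.005 M; filtration through basic alumina, used at once
Reagents that add atoms: none
Why: The sodium tosylhydrazone salt should lose sulfinate to give aryldiazomethane 17, Rh2(OAc)4 turns it into a carbenoid that tetrahydrothiophene intercepts as sulfonium ylide 18, and the ylide carbon (C4) adds to the tethered aldehyde carbon (C3) to give a betaine that expels the sulfide and closes to the oxirane. The closest known reaction type is the Corey–Chaykovsky epoxidation in its catalytic carbenoid/sulfide form, run here intramolecularly. The pyran ring is closed by 6-exo-trig attack of C4 on the C3 carbonyl and the oxirane by 3-exo-tet displacement of the sulfonium group. C2 is carried in from 16; C3 and C4 are set because the displacement needs alkoxide and sulfonium antiperiplanar (trans-diaxial, the sulfonium also being pushed axial by the C5 benzyloxy group), which with the C2 aryl equatorial places the oxygen cis to the aryl, while betaines that cannot reach this geometry should revert. The step needs ylide formation to outrun enolisation of the acidic C2–H aldehyde and carbenoid C–H insertion (into C2–H or the neighbouring OCH2Ph), which the absence of free base and the excess sulfide should secure.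

Step 15
Reactants: 19 (2R,3R,4R)-6,8-dibromo-5,7,3',4'-tetrakis(benzyloxy)-3,4-epoxyflavan; 5 8-bromo-4β-(2,6-dimethylphenylthio)-5,7,3',4'-tetra-O-benzylepicatechin
Product: 20 [6,8-dibromo-5,7,3',4'-tetra-O-benzylepicatechin]-(4β→6)-[8-bromo-4β-(2,6-dimethylphenylthio)-5,7,3',4'-tetra-O-benzylepicatechin]
Conditions: 5 (1.5 equiv), BF3·OEt2 (0.2 equiv), CH2Cl2, −78 °C
Reagents that add atoms: none
Why: Friedel–Crafts opening of the benzylic epoxide; the Lewis acid opens the oxirane at C4 (cation stabilised by O1, 5-O and 7-O) and C6 of 5, its only free ring position, should attack anti to the C3 oxygen to give the 3,4-trans (4β→6) bond, the thioether of 5 being inert to BF3 and the electrophile being fully bromine-capped.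

Step 16
Reactants: 20 [6,8-dibromo-5,7,3',4'-tetra-O-benzylepicatechin]-(4β→6)-[8-bromo-4β-(2,6-dimethylphenylthio)-5,7,3',4'-tetra-O-benzylepicatechin]; 6 4β-(2-ethoxyethoxy)-5,7,3',4'-tetra-O-benzylepicatechin
Product: 21 [6,8-dibromo-5,7,3',4'-tetra-O-benzylepicatechin]-(4β→6)-[8-bromo-5,7,3',4'-tetra-O-benzylepicatechin]-(4β→8)-[4β-(2-ethoxyethoxy)-5,7,3',4'-tetra-O-benzylepicatechin]
Conditions: 6 (2.5 equiv), I2 (1.2 equiv), Ag2O (1.2 equiv), MS 4 Å, CH2Cl2, −78 to −30 °C
Reagents that add atoms: none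
Why: Soft iodonium activation of the thioether (thioglycoside-type activation, orthogonal to the hard alkoxy leaving group of 6) should release the C4 cation of the lower unit of 20, which C8 of 6, its most nucleophilic position, captures trans to the 3-OH (4β→8).

Step 17
Reactants: 21 [6,8-dibromo-5,7,3',4'-tetra-O-benzylepicatechin]-(4β→6)-[8-bromo-5,7,3',4'-tetra-O-benzylepicatechin]-(4β→8)-[4β-(2-ethoxyethoxy)-5,7,3',4'-tetra-O-benzylepicatechin]; 3 8-bromo-5,7,3',4'-tetra-O-benzyl-(−)-epicatechin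
Product: 22 [6,8-dibromo-5,7,3',4'-tetra-O-benzylepicatechin]-(4β→6)-[8-bromo-5,7,3',4'-tetra-O-benzylepicatechin]-(4β→8)-[5,7,3',4'-tetra-O-benzylepicatechin]-(4β→6)-[8-bromo-5,7,3',4'-tetra-O-benzylepicatechin]
Conditions: 3 (3 equiv), TMSOTf (0.2 equiv), CH2Cl2, −78 °C
Reagents that add atoms: none
Why: Lewis-acid ionisation of the 4-alkoxy group and Friedel–Crafts capture by C6 of the C8-capped unit 3, trans to the 3-OH, should give the last 4β→6 interflavan bond, the excess of 3 suppressing self-condensation.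

Step 18
Reactants: 22 [6,8-dibromo-5,7,3',4'-tetra-O-benzylepicatechin]-(4β→6)-[8-bromo-5,7,3',4'-tetra-O-benzylepicatechin]-(4β→8)-[5,7,3',4'-tetra-O-benzylepicatechin]-(4β→6)-[8-bromo-5,7,3',4'-tetra-O-benzylepicatechin]
Product: 23 epicatechin-(4β→6)-epicatechin-(4β→8)-epicatechin-(4β→6)-epicatechin (target)
Conditions: H2 (1 atm), 20% Pd(OH)2/C, Et3N (5 equiv), THF/MeOH/H2O, rt
Reagents that add atoms: none
Why: Hydrogenolysis should remove all sixteen benzyl ethers and reduce the four aryl C–Br bonds in one operation, triethylamine buffering the HBr so that the acid-labile interflavan bonds and all stereocentres survive.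

Compound list
1 | (−)-epicatechin | Oc1cc(O)c2c(c1)O[C@H](c1ccc(O)c(O)c1)[C@H](O)C2 | starting material
2 | 5,7,3',4'-tetra-O-benzyl-(−)-epicatechin | c1(OCc9ccccc9)cc(OCc9ccccc9)c2c(c1)O[C@H](c1ccc(OCc9ccccc9)c(OCc9ccccc9)c1)[C@H](O)C2 | intermediate
3 | 8-bromo-5,7,3',4'-tetra-O-benzyl-(−)-epicatechin | c1(OCc9ccccc9)cc(OCc9ccccc9)c2c(c1Br)O[C@H](c1ccc(OCc9ccccc9)c(OCc9ccccc9)c1)[C@H](O)C2 | intermediate
4 | 8-bromo-4β-(2-ethoxyethoxy)-5,7,3',4'-tetra-O-benzylepicatechin | c1(OCc9ccccc9)cc(OCc9ccccc9)c2c(c1Br)O[C@H](c1ccc(OCc9ccccc9)c(OCc9ccccc9)c1)[C@H](O)[C@H]2OCCOCC | intermediate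
5 | 8-bromo-4β-(2,6-dimethylphenylthio)-5,7,3',4'-tetra-O-benzylepicatechin | c1(OCc9ccccc9)cc(OCc9ccccc9)c2c(c1Br)O[C@H](c1ccc(OCc9ccccc9)c(OCc9ccccc9)c1)[C@H](O)[C@H]2Sc1c(C)cccc1C | intermediate
6 | 4β-(2-ethoxyethoxy)-5,7,3',4'-tetra-O-benzylepicatechin | c1(OCc9ccccc9)cc(OCc9ccccc9)c2c(c1)O[C@H](c1ccc(OCc9ccccc9)c(OCc9ccccc9)c1)[C@H](O)[C@H]2OCCOCC | intermediate
7 | 2,4,6-trihydroxybenzaldehyde | O=Cc1c(O)cc(O)cc1O | starting material
8 | 2,4-bis(benzyloxy)-6-hydroxybenzaldehyde | O=Cc1c(O)cc(OCc9ccccc9)cc1OCc9ccccc9 | intermediate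
9 | 2,4-bis(benzyloxy)-3,5-dibromo-6-hydroxybenzaldehyde | O=Cc1c(O)c(Br)c(OCc9ccccc9)c(Br)c1OCc9ccccc9 | intermediate
10 | 3,4-bis(benzyloxy)benzaldehyde | O=Cc1ccc(OCc9ccccc9)c(OCc9ccccc9)c1 | starting material
11 | ethyl (E)-3-[3,4-bis(benzyloxy)phenyl]prop-2-enoate | CCOC(=O)/C=C/c1ccc(OCc9ccccc9)c(OCc9ccccc9)c1 | intermediate
12 | (E)-3-[3,4-bis(benzyloxy)phenyl]prop-2-en-1-ol | OC/C=C/c1ccc(OCc9ccccc9)c(OCc9ccccc9)c1 | intermediate
13 | (E)-3-[3,4-bis(benzyloxy)phenyl]prop-2-en-1-yl methyl carbonate | COC(=O)OC/C=C/c1ccc(OCc9ccccc9)c(OCc9ccccc9)c1 | intermediate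
14 | 2,4-bis(benzyloxy)-3,5-dibromo-6-{[(1S)-1-[3,4-bis(benzyloxy)phenyl]prop-2-en-1-yl]oxy}benzaldehyde | O=Cc1c(O[C@@H](C=C)c2ccc(OCc9ccccc9)c(OCc9ccccc9)c2)c(Br)c(OCc9ccccc9)c(Br)c1OCc9ccccc9 | intermediate
15 | E tosylhydrazone of 14 | Cc1ccc(cc1)S(=O)(=O)N/N=C/c1c(O[C@@H](C=C)c2ccc(OCc9ccccc9)c(OCc9ccccc9)c2)c(Br)c(OCc9ccccc9)c(Br)c1OCc9ccccc9 | intermediate
16 | E tosylhydrazone bearing the (1R)-1-aryl-2-oxoethyl ether (C3 aldehyde) | Cc1ccc(cc1)S(=O)(=O)N/N=C/c1c(O[C@@H](C=O)c2ccc(OCc9ccccc9)c(OCc9ccccc9)c2)c(Br)c(OCc9ccccc9)c(Br)c1OCc9ccccc9 | intermediate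
17 | aryldiazomethane from 16 (diazo carbon = future C4) | [N-]=[N+]=Cc1c(O[C@@H](C=O)c2ccc(OCc9ccccc9)c(OCc9ccccc9)c2)c(Br)c(OCc9ccccc9)c(Br)c1OCc9ccccc9 | intermediate
18 | tetrahydrothiophenium benzylide (sulfonium ylide at future C4) | [CH-]([S+]7CCCC7)c1c(O[C@@H](C=O)c2ccc(OCc9ccccc9)c(OCc9ccccc9)c2)c(Br)c(OCc9ccccc9)c(Br)c1OCc9ccccc9 | intermediate
19 | (2R,3R,4R)-6,8-dibromo-5,7,3',4'-tetrakis(benzyloxy)-3,4-epoxyflavan (oxirane cis to the C2 aryl) | c1(OCc9ccccc9)c(Br)c(OCc9ccccc9)c2c(c1Br)O[C@H](c1ccc(OCc9ccccc9)c(OCc9ccccc9)c1)[C@@H]3O[C@H]23 | intermediate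
20 | [6,8-dibromo-5,7,3',4'-tetra-O-benzylepicatechin]-(4β→6)-[8-bromo-4β-(2,6-dimethylphenylthio)-5,7,3',4'-tetra-O-benzylepicatechin] | c1(OCc9ccccc9)c(Br)c(OCc9ccccc9)c2c(c1Br)O[C@H](c1ccc(OCc9ccccc9)c(OCc9ccccc9)c1)[C@H](O)[C@H]2c1c(OCc9ccccc9)c(Br)c2c(c1OCc9ccccc9)[C@H](Sc1c(C)cccc1C)[C@@H](O)[C@@H](c1ccc(OCc9ccccc9)c(OCc9ccccc9)c1)O2 | intermediate
21 | [6,8-dibromo-5,7,3',4'-tetra-O-benzylepicatechin]-(4β→6)-[8-bromo-5,7,3',4'-tetra-O-benzylepicatechin]-(4β→8)-[4β-(2-ethoxyethoxy)-5,7,3',4'-tetra-O-benzylepicatechin] | c1(OCc9ccccc9)c(Br)c(OCc9ccccc9)c2c(c1Br)O[C@H](c1ccc(OCc9ccccc9)c(OCc9ccccc9)c1)[C@H](O)[C@H]2c1c(OCc9ccccc9)c(Br)c2c(c1OCc9ccccc9)[C@H](c1c(OCc9ccccc9)cc(OCc9ccccc9)c3c1O[C@H](c1ccc(OCc9ccccc9)c(OCc9ccccc9)c1)[C@H](O)[C@H]3OCCOCC)[C@@H](O)[C@@H](c1ccc(OCc9ccccc9)c(OCc9ccccc9)c1)O2 | intermediate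
22 | [6,8-dibromo-5,7,3',4'-tetra-O-benzylepicatechin]-(4β→6)-[8-bromo-5,7,3',4'-tetra-O-benzylepicatechin]-(4β→8)-[5,7,3',4'-tetra-O-benzylepicatechin]-(4β→6)-[8-bromo-5,7,3',4'-tetra-O-benzylepicatechin] | c1(OCc9ccccc9)c(Br)c(OCc9ccccc9)c2c(c1Br)O[C@H](c1ccc(OCc9ccccc9)c(OCc9ccccc9)c1)[C@H](O)[C@H]2c1c(OCc9ccccc9)c(Br)c2c(c1OCc9ccccc9)[C@H](c1c(OCc9ccccc9)cc(OCc9ccccc9)c3c1O[C@H](c1ccc(OCc9ccccc9)c(OCc9ccccc9)c1)[C@H](O)[C@H]3c1c(OCc9ccccc9)c(Br)c3c(c1OCc9ccccc9)C[C@@H](O)[C@@H](c1ccc(OCc9ccccc9)c(OCc9ccccc9)c1)O3)[C@@H](O)[C@@H](c1ccc(OCc9ccccc9)c(OCc9ccccc9)c1)O2 | intermediate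
23 | epicatechin-(4β→6)-epicatechin-(4β→8)-epicatechin-(4β→6)-epicatechin | Oc1cc(O)c2c(c1)O[C@H](c1ccc(O)c(O)c1)[C@H](O)[C@H]2c1c(O)cc2c(c1O)[C@H](c1c(O)cc(O)c3c1O[C@H](c1ccc(O)c(O)c1)[C@H](O)[C@H]3c1c(O)cc3c(c1O)C[C@@H](O)[C@@H](c1ccc(O)c(O)c1)O3)[C@@H](O)[C@@H](c1ccc(O)c(O)c1)O2 | target

Total step count: 18. Longest linear sequence: 11 steps (10 → 11 → 12 → 13 → 14 → 15 → 16 → 19 → 20 → 21 → 22 → 23).

Steps most likely to fail

Step 14. Proton transfer from the acidic C2–H to the ylide or the hydrazone anion (epimerisation, then alkylation of the enolate), carbenoid C–H insertion into C2–H or the neighbouring benzyloxy CH2, betaine formation that does not revert (oxirane trans to the aryl), or hydride-shift decomposition of the labile oxirane may each take over. The fallback sets out from 14 and comes back at 20; it still closes the pyran ring at C3–C4, now by metathesis. Wittig methylenation of 14 (Ph3P=CH2, THF) should give the styrene–allyl ether diene F1. Grubbs II (CH2Cl2, 40 °C) should close it to the 2H-chromene (flav-3-ene) F2. Hydroboration–oxidation (BH3·THF, then H2O2/NaOH), anti to the C2 aryl, should give the 2,3-trans flavan-3-ol F3. Dess–Martin oxidation should give the flavan-3-one F4. L-Selectride at −78 °C should deliver hydride equatorially to give the 2,3-cis flavan-3-ol F5. DDQ/2-ethoxyethanol should then give the 4β-(2-ethoxyethoxy) ether F6. BF3·OEt2-mediated coupling of F6 with 5 (thioether inert) should give 20.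

Step 15. Lewis-acid-induced 1,2-hydride shift of the oxirane (to the flavan-3-one) or elimination may outrun capture by the hindered, bromine-deactivated C6 nucleophile. The fallback sets out from 19 and comes back at 20. The oxirane is solvolysed without Lewis acid (AcOH/NaOAc, CH2Cl2, 0 °C), the small and abundant acetate opening C4 trans to the C3 oxygen, to give the storable 4β-acetoxy-3-ol F7. F7 is then coupled with 5 under BF3·OEt2 at −78 °C (acetoxy activated in the presence of the thioether) to give 20.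

Step 16. Electrophilic iodination of nucleophile 6 at C8, or silver-assisted ionisation of its own alkoxy group with self-condensation, may compete with thioether activation. The fallback sets out from 20 and comes back at 21. The thioether of 20 is activated (I2, Ag2O) in the presence of a large, recoverable excess of the simple nucleophile 2, which carries no leaving group, to give the trimer with an unfunctionalised terminal unit F8. DDQ/2-ethoxyethanol then oxidises its only flavan CH2 (C4 of the terminal unit), trans to the 3-OH, to give 21.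

Further compounds
F1 | step 14 | 4,6-bis(benzyloxy)-3,5-dibromo-2-{[(1S)-1-[3,4-bis(benzyloxy)phenyl]prop-2-en-1-yl]oxy}styrene | C=Cc1c(O[C@@H](C=C)c2ccc(OCc9ccccc9)c(OCc9ccccc9)c2)c(Br)c(OCc9ccccc9)c(Br)c1OCc9ccccc9
F2 | step 14 | (2S)-5,7-bis(benzyloxy)-2-[3,4-bis(benzyloxy)phenyl]-6,8-dibromo-2H-chromene | c1(OCc9ccccc9)c(Br)c(OCc9ccccc9)c2c(c1Br)O[C@H](c1ccc(OCc9ccccc9)c(OCc9ccccc9)c1)C=C2
F3 | step 14 | 6,8-dibromo-5,7,3',4'-tetra-O-benzyl-(+)-catechin (2R,3S; 2,3-trans) | c1(OCc9ccccc9)c(Br)c(OCc9ccccc9)c2c(c1Br)O[C@H](c1ccc(OCc9ccccc9)c(OCc9ccccc9)c1)[C@@H](O)C2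
F4 | step 14 | (2R)-5,7-bis(benzyloxy)-2-[3,4-bis(benzyloxy)phenyl]-6,8-dibromochroman-3-one | c1(OCc9ccccc9)c(Br)c(OCc9ccccc9)c2c(c1Br)O[C@H](c1ccc(OCc9ccccc9)c(OCc9ccccc9)c1)C(=O)C2
F5 | step 14 | 6,8-dibromo-5,7,3',4'-tetra-O-benzyl-(−)-epicatechin (2R,3R; 2,3-cis) | c1(OCc9ccccc9)c(Br)c(OCc9ccccc9)c2c(c1Br)O[C@H](c1ccc(OCc9ccccc9)c(OCc9ccccc9)c1)[C@H](O)C2
F6 | step 14 | 6,8-dibromo-4β-(2-ethoxyethoxy)-5,7,3',4'-tetra-O-benzylepicatechin | c1(OCc9ccccc9)c(Br)c(OCc9ccccc9)c2c(c1Br)O[C@H](c1ccc(OCc9ccccc9)c(OCc9ccccc9)c1)[C@H](O)[C@H]2OCCOCC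
F7 | step 15 | 4β-acetoxy-6,8-dibromo-5,7,3',4'-tetra-O-benzylepicatechin | c1(OCc9ccccc9)c(Br)c(OCc9ccccc9)c2c(c1Br)O[C@H](c1ccc(OCc9ccccc9)c(OCc9ccccc9)c1)[C@H](O)[C@H]2OC(C)=O
F8 | step 16 | [6,8-dibromo-5,7,3',4'-tetra-O-benzylepicatechin]-(4β→6)-[8-bromo-5,7,3',4'-tetra-O-benzylepicatechin]-(4β→8)-[5,7,3',4'-tetra-O-benzylepicatechin] | c1(OCc9ccccc9)c(Br)c(OCc9ccccc9)c2c(c1Br)O[C@H](c1ccc(OCc9ccccc9)c(OCc9ccccc9)c1)[C@H](O)[C@H]2c1c(OCc9ccccc9)c(Br)c2c(c1OCc9ccccc9)[C@H](c1c(OCc9ccccc9)cc(OCc9ccccc9)c3c1O[C@H](c1ccc(OCc9ccccc9)c(OCc9ccccc9)c1)[C@H](O)C3)[C@@H](O)[C@@H](c1ccc(OCc9ccccc9)c(OCc9ccccc9)c1)O2
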